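X at 12.0 min reads 30.2% of the Z charged on Tuesday and 30.4% on Sunday, with equal G and different Z, but 16.8% on Friday, with 6.2 mM of G against 12.5 mM and with 5 mM of Z.

| flask | Z | G | remark | time |
|---|---|---|---|---|
| Tuesday's | 2.5 mM | 12.5 mM | run made earlier |  |
| Sunday's | 3.8 mM | 12.5 mM | run made earlier |  |
| Friday's | 5 mM | 6.2 mM | run made earlier |  |
| flask | 5.0 mM | 12.5 mM |  | 12 min |

| run | time / min | X / % | L / % |
|---|---|---|---|
| Tuesday's | 1.50 | 4.7 | 8.6 |
| Tuesday's | 4.00 | 10.3 | 9.5 |
| Tuesday's | 8.00 | 24.0 | 9.8 |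
| Tuesday's | 12.0 | 30.2 | 9.3 |
| Sunday's | 1.00 | 4.6 | 4.2 |
| Sunday's | 2.00 | 5.1 | 8.3 |
| Sunday's | 5.00 | 13.8 | 10.7 |
| Sunday's | 12.0 | 30.4 | 12.6 |
| Friday's | 1.00 | 1.0 | 4.2 |
| Friday's | 2.00 | 4.1 | 5.0 |
| Friday's | 5.00 | 8.3 | 8.0 |
| Friday's | 12.0 | 16.8 | 9.7 |

(standard deviation of a reading: 1 percentage point)

* share of X in X plus L at 20 s
* share of X in X plus L at 12 min
* which of X and L there is more of at 12 min

- what was read earlier has a scatter of 1 percentage point, one standard deviation

I keep a ledger in fractions of the Z charged, with Z as the limiting reagent, since the flask holds 12.5 mM of G against 5.0 mM of Z. The first entry is L, which levels off, and its readings at 12 min average 10.5%. The second entry is the rest, 89.5%, which is what I expect to turn into X.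

For each run I take the natural log of the rest before X forms over the rest at 12 min, then divide by the G charged. This gives 0.0324 mM⁻¹ on Tuesday, 0.0342 mM⁻¹ on Sunday and 0.0332 mM⁻¹ on Friday. Their mean, 0.0333 mM⁻¹, is my turnover count per unit of G over 12 min.

The flask's count is 0.416, so I reckon its books to close at 12 min with X 30.4%, L 10.5% and rest 59.0%. That puts X ahead, with a share of 74.3%. At 20 s the same count gives X 1.03%, about the scatter of 1 percentage point, and the earliest reading comes later, at 1.00 min, so I commit to no early share.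

The forecast gives 43% at 20 s, 73% at 12 min and X in the lead, holding that “L is an early burst that levels off”.

The flask gives 31.3% at 20 s and 73.6% at 12 min, with X 29.6% and L 10.6%.

    Z → J (k = 0.259 s⁻¹)
    Z → D (k = 0.0308 s⁻¹)
    D ⇌ Q (K = 1.10, k = 0.195 s⁻¹)
    G + J → X (k = 0.0499 M⁻¹ s⁻¹)
    G + D → L (k = 1.86 M⁻¹ s⁻¹)

The forecast's early share stands 12 points above the flask's. At 12.0 min the rest I reckoned, 59.0%, stands in the flask as J, 59.8%. A neighbour flask charged with 50 mM of G has a count of 1.66, which reckons X at 72.5% and the rest at 17.0%. That neighbour holds X 72.8%, L 10.6% and J 16.6%.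

The numbers in the tables are simulated for substances that don't exist, noise included.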